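**Retrosynthetic overview**
- 8 ⇒ C2–C1' bond: 2-zincated chromone 7 + aryl bromide 6 (Negishi). C2 is normally an acceptor carbon (enone beta-carbon); here it is a carbanion (beta-acylvinyl anion, homoenolate-type d3 reagent; also a metalated enol ether, a masked aroyl anion), so two electrophilic carbons are joined.
- 7 ⇒ chromone 5 by C2–H zincation.
- 5 ⇒ acetophenone 3 + one carbon from DMF-DMA, via enaminone 4 (O-cyclisation closes ring C).
- 3 ⇒ 3,4,5-trimethoxyphenol 1 + acetic acid (Friedel–Crafts).
- Ring order: ring A bought in 1, ring C built in step 2, ring B bought intact in 6 and attached last.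

Assumption: the target has no stereocentre (it is achiral), so no step needs stereocontrol; 6 and TMPZnCl·LiCl (THF solution) are taken as catalogue items.

**Route**

Step 1
Reactants: 1 3,4,5-trimethoxyphenol
Product: 3 1-(6-hydroxy-2,3,4-trimethoxyphenyl)ethan-1-one, via difluoroboron chelate 2 (not isolated)
Conditions: AcOH (solvent), BF3·OEt2 (3 equiv), 85 °C, 3 h; then H2O, 60 °C, 30 min
Reagents that add atoms: acetic acid, CC(=O)O
Why: BF3-mediated Friedel–Crafts C-acylation (Nencki type) of the electron-rich phenol can only go to the two equivalent free carbons ortho to OH and stops at mono-acylation because the ketone is held as the deactivated difluoroboron chelate 2, which water cleaves to 3; no stereocentre is formed.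

Step 2
Reactants: 3 1-(6-hydroxy-2,3,4-trimethoxyphenyl)ethan-1-one
Product: 5 5,6,7-trimethoxy-4H-chromen-4-one, via enaminone 4 (not isolated)
Conditions: Me2NCH(OMe)2 (2.5 equiv), toluene, 110 °C, 4 h; evaporate; AcOH, 100 °C, 2 h
Reagents that add atoms: N,N-dimethylformamide dimethyl acetal, COC(OC)N(C)C
Why: Condensation of the methyl ketone with the formamide acetal gives the push–pull enaminone 4, and in hot acid the ortho phenol adds to its beta-carbon and dimethylamine is lost (enaminone chromone synthesis, intramolecular oxa-Michael addition–elimination), closing ring C with C2 and C3 unsubstituted; no stereocentre is formed.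

Step 3
Reactants: 5 5,6,7-trimethoxy-4H-chromen-4-one; 6 4-bromo-2,6-dimethoxyphenol
Product: 8 ageconyflavone C, via 2-chromonylzinc chloride 7 (not isolated)
Conditions: TMPZnCl·LiCl (TMP = 2,2,6,6-tetramethylpiperidin-1-yl; 1.1 equiv to 5), THF, −30 to 25 °C, 1 h, no Lewis acid additive; then 7 (1.3 equiv) added over 1 h to 6 (1.0 equiv), Pd(OAc)2 (2 mol %), SPhos (2-dicyclohexylphosphino-2',6'-dimethoxybiphenyl, 4 mol %), THF, 25 to 50 °C; aq NH4Cl
Reagents that add atoms: none
Why: Without a carbonyl-complexing Lewis acid the amide base removes C2–H, the most acidic proton of the chromone (vinylic, next to the ring oxygen), to give the 2-zincated chromone 7, a beta-acylvinyl anion in which the normally electrophilic C2 has reversed polarity, and this carbanion is joined to the electrophilic C–Br carbon of 6 by Negishi cross-coupling, which with the zerovalent palladium/SPhos catalyst outruns protonolysis of the carbon–zinc bond by the free phenol; no stereocentre is formed.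

**Compound list**
1 | 3,4,5-trimethoxyphenol | COc1cc(O)cc(OC)c1OC | starting material
2 | difluoroboron chelate of 3 (2,2-difluoro-5,6,7-trimethoxy-4-methyl-1,3,2-benzodioxaborinine; boron on the phenolate oxygen and datively on the ketone oxygen) | CC1=[O+][B-](F)(F)Oc2cc(OC)c(OC)c(OC)c12 | intermediate
3 | 1-(6-hydroxy-2,3,4-trimethoxyphenyl)ethan-1-one (2'-hydroxy-4',5',6'-trimethoxyacetophenone) | CC(=O)c1c(O)cc(OC)c(OC)c1OC | intermediate
4 | (E)-3-(dimethylamino)-1-(6-hydroxy-2,3,4-trimethoxyphenyl)prop-2-en-1-one | CN(C)/C=C/C(=O)c1c(O)cc(OC)c(OC)c1OC | intermediate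
5 | 5,6,7-trimethoxy-4H-chromen-4-one | COc1cc2occc(=O)c2c(OC)c1OC | intermediate
6 | 4-bromo-2,6-dimethoxyphenol | COc1cc(Br)cc(OC)c1O | starting material
7 | (5,6,7-trimethoxy-4-oxo-4H-chromen-2-yl)zinc chloride, LiCl adduct | COc1cc2oc([Zn]Cl)cc(=O)c2c(OC)c1OC | intermediate
8 | ageconyflavone C, 2-(4-hydroxy-3,5-dimethoxyphenyl)-5,6,7-trimethoxy-4H-chromen-4-one (achiral) | COc1cc(-c2cc(=O)c3c(OC)c(OC)c(OC)cc3o2)cc(OC)c1O | target

**Count**
Total steps: 3. Longest linear sequence: 3 (1 → 3 → 5 → 8); 6 enters in step 3.

**Steps most likely to fail, with fallbacks**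

Step 3 (highest risk). The free phenol of 6 may protonate 7 before transmetalation, the electron-rich bromide adds slowly to zerovalent palladium, and C3 or C8 metalation could compete with C2. Fallback: set out from 6 and silylate it (TBSCl, imidazole, DMF, 25 °C) to (4-bromo-2,6-dimethoxyphenoxy)(tert-butyl)dimethylsilane F1. Couple F1 with 7 (Pd(OAc)2, SPhos, THF, 50 °C) to 2-[4-(tert-butyldimethylsilyloxy)-3,5-dimethoxyphenyl]-5,6,7-trimethoxy-4H-chromen-4-one F2. Remove the silyl group (TBAF, THF, 0 °C) to come back at 8. This protecting-group detour costs two steps but takes the acidic proton out of the key coupling; it does not cure a regiochemistry problem in the zincation.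

Step 2. The 2,6-disubstituted aryl ketone may condense slowly with the formamide acetal, which when hot can also O-methylate the phenol. Fallback: set out from 3 and formylate the methyl group by Claisen condensation with ethyl formate (NaH, THF, 0 to 25 °C). This gives the cyclic hemiacetal 2-hydroxy-5,6,7-trimethoxychroman-4-one F3 (racemic, in equilibrium with the open beta-keto aldehyde). Dehydrate F3 (cat. H2SO4, AcOH, 60 °C) to come back at 5.

Step 1. O-acetylation without C-acylation, or Lewis-acid demethylation of the methoxy group next to the new ketone, are the risks. Fallback: set out from 1 and acetylate the phenol (Ac2O, pyridine, 25 °C) to 3,4,5-trimethoxyphenyl acetate F4. Carry out a photo-Fries rearrangement (254 nm, degassed cyclohexane, 25 °C); this Lewis-acid-free radical-pair acyl shift can only reach the free ortho position because the para position is blocked, and it comes back at 3.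

**Further compounds**
F1 | step 3 | (4-bromo-2,6-dimethoxyphenoxy)(tert-butyl)dimethylsilane | COc1cc(Br)cc(OC)c1O[Si](C)(C)C(C)(C)C
F2 | step 3 | 2-[4-(tert-butyldimethylsilyloxy)-3,5-dimethoxyphenyl]-5,6,7-trimethoxy-4H-chromen-4-one | COc1cc(-c2cc(=O)c3c(OC)c(OC)c(OC)cc3o2)cc(OC)c1O[Si](C)(C)C(C)(C)C
F3 | step 2 | 2-hydroxy-5,6,7-trimethoxychroman-4-one (racemic) | COc1cc2OC(O)CC(=O)c2c(OC)c1OC
F4 | step 1 | 3,4,5-trimethoxyphenyl acetate | CC(=O)Oc1cc(OC)c(OC)c(OC)c1
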